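The pyran ring C of the upper flavan unit is disconnected into an aryloxy-benzylidene fragment (C4a/C8a–O1–C2) and a two-carbon 1,2-dioxygenated fragment (C3–C4). The key step is a catalytic enantioselective oxa-Povarov-type [4+2] annulation of the aryl oxocarbenium ion released from mixed acetal 11 with the symmetric Z-enediol bis-silyl ether 13. It forms the C2–C3 and C4–C4a bonds in one operation and gives a benzyl-protected 2,3-cis-leucocyanidin. It exploits that C4a lies ortho and para to three ring A oxygens and that C4, left as an ionisable benzylic carbinol, can then be joined 4β→8 to an epicatechin-derived 4β-carboxymethyl lower unit; hydrogenolysis ends the route.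

Key step: step 8

Assumption: one enantiomer of the catalyst anion of step 8 is taken to leave the Si face of C2 of the oxocarbenium ion open; a calibration run settles which.
Remark: the configuration at C4 of 15 is of no consequence, because C4 is ionised and set anew in step 9; a C4 epimer, if formed, converges.

Step 1
Reactants: 1 (−)-epicatechin
Product: 2 5,7,3′,4′-tetra-O-benzyl-(−)-epicatechin
Conditions: BnBr, K2CO3, DMF, 0 °C → rt
Reagents that add atoms: benzyl bromide BrCc1ccccc1
Why: Williamson etherification in which K2CO3 deprotonates only the four phenols, so the secondary 3-OH stays free and no stereocentre is touched.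

Step 2
Reactants: 2 5,7,3′,4′-tetra-O-benzyl-(−)-epicatechin
Product: 3 (2R,3R,4S)-5,7-bis(benzyloxy)-2-[3,4-bis(benzyloxy)phenyl]-4-(2-ethoxyethoxy)chroman-3-ol (4β-ether)
Conditions: DDQ, EtOCH2CH2OH, CH2Cl2, rt
Reagents that add atoms: 2-ethoxyethanol CCOCCO
Why: Benzylic C–H oxidation, in which DDQ abstracts hydride from C4 and the alcohol captures the ring-A-stabilised cation trans to the 3-OH, which sets the 4β (4S) ether.

Step 3
Reactants: 4 benzyl acetate
Product: 5 1-(benzyloxy)-1-(tert-butyldimethylsilyloxy)ethene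
Conditions: LiN(iPr)2, THF, −78 °C; TBSCl, DMPU, −78 °C → rt
Reagents that add atoms: tert-butyldimethylsilyl chloride CC(C)(C)[Si](C)(C)Cl
Why: Silyl ketene acetal formation by O-silylation of the ester enolate, which the hindered silyl chloride in the presence of DMPU favours over C-silylation.

Step 4
Reactants: 3 4β-(2-ethoxyethoxy) ether; 5 1-(benzyloxy)-1-(tert-butyldimethylsilyloxy)ethene
Product: 6 benzyl 2-[(2R,3R,4S)-5,7-bis(benzyloxy)-2-[3,4-bis(benzyloxy)phenyl]-3-hydroxychroman-4-yl]acetate
Conditions: TMSOTf (10 mol%), 5 (2.5 equiv), CH2Cl2, 4 Å MS, −78 °C; aq. citric acid work-up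
Reagents that add atoms: none
Why: Mukaiyama-type substitution in which the silyl triflate ionises the 4-alkoxy group and the ketene acetal adds to the C4 cation from the β face, anti to the 3-OH and the 2-aryl group, which sets 4S (3,4-trans).

Step 5
Reactants: 7 3,4-bis(benzyloxy)benzaldehyde
Product: 8 1,2-bis(benzyloxy)-4-(dimethoxymethyl)benzene
Conditions: HC(OMe)3, p-TsOH (cat.), MeOH, rt; Et3N quench
Reagents that add atoms: trimethyl orthoformate COC(OC)OC; methanol CO
Why: Acid-catalysed acetalisation driven to completion by the orthoformate as water scavenger.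

Step 6
Reactants: 8 1,2-bis(benzyloxy)-4-(dimethoxymethyl)benzene; 9 3,5-bis(benzyloxy)phenol
Product: 11 racemic mixed acetal 1,3-bis(benzyloxy)-5-{[3,4-bis(benzyloxy)phenyl](methoxy)methoxy}benzene, via alpha-chloro ether 10 (not isolated)
Conditions: AcCl, CH2Cl2, 0 °C → rt, evaporate; then 9, NaH, THF, −20 → 0 °C; Et3N-deactivated silica
Reagents that add atoms: none
Why: Acetal–acyl chloride exchange gives the α-chloro ether, and the sodium phenoxide then displaces chloride on oxygen in an SN1-like Williamson etherification; the acetal carbon is racemic and is planarised in step 8.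

Step 7
Reactants: 12 glycolaldehyde dimer
Product: 13 (Z)-1,2-bis(trimethylsilyloxy)ethene
Conditions: TMSCl, Et3N, DMF, 80 °C; distillation
Reagents that add atoms: chlorotrimethylsilane C[Si](C)(C)Cl
Why: Silyl enol ether formation in which heating cracks the dimer to glycolaldehyde and both the hydroxyl and the enol oxygen are silylated, the Z isomer being favoured for 1,2-dioxygenated alkenes.

Step 8
Reactants: 11 racemic mixed acetal; 13 (Z)-1,2-bis(trimethylsilyloxy)ethene
Product: 15 (2R,3R,4R)-5,7-bis(benzyloxy)-2-[3,4-bis(benzyloxy)phenyl]chromane-3,4-diol (all-cis), via bis-trimethylsilyl ether 14 (not isolated)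
Conditions: IDPi acid HN[P(=NSO2CF3)(O2C20H10Ar2)]2 (Ar = 3,5-(CF3)2C6H3; O2C20H10Ar2 = 3,3′-diaryl-1,1′-binaphthalene-2,2′-diolate) (5 mol%, of the enantiomeric series that gives 15), 13 (2.5 equiv), toluene, −78 °C; then K2CO3, MeOH, 0 °C
Reagents that add atoms: none
Why: Proposed new method: the acid, silylated in situ by 13, ionises the methoxy oxygen of 11 to the (E)-aryl oxocarbenium ion, a cationic 2-oxadiene spanning C4a=C8a–O1=C2 that stays ion-paired inside the chiral anion; a carbon of 13 adds to C2 (C2–C3 bond) and the silyloxocarbenium ion so formed at C4 is trapped by the ortho carbon C4a (C4–C4a bond), a formal inverse-electron-demand [4+2] annulation whose closest known relatives are the SnCl4-promoted oxa-Povarov reaction of phenol-derived mixed acetals with alkenes and the IDPi-catalysed enantioselective addition of enol silanes to oxocarbenium ions from O,O-acetals. The pyran ring closes by a 6-exo-trig Friedel–Crafts attack of the arene (its C4a=C8a bond inside the new ring) on the C4 oxocarbenium carbon. C2 and C3 are set together: the endo (synclinal) approach of the Z-enediol to the E-oxocarbenium ion, the same topology as the syn-selective open-transition-state Mukaiyama addition to acetals, places the 2-aryl group and the C3 oxygen cis, and the confined anion leaves only the Si face of C2 open, which fixes (2R,3R); C4 forms cis to C3 by the suprafacial closure but is reset in step 9. Regiochemistry needs no control because 13 is symmetric and both ortho positions of the 3,5-bis(benzyloxy)phenoxy ring are equivalent; loss of methoxide and not of aryloxide is secured by the higher basicity of the alkyl oxygen towards silylium, and the three activating oxygens around C4a make ring closure faster than intermolecular arylation. The K2CO3/MeOH work-up cleaves both silyl ethers of 14 to give diol 15.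

Step 9
Reactants: 15 all-cis 3,4-diol; 6 lower-unit benzyl ester
Product: 16 benzyl 2-[(2R,3R,4S)-5,7-bis(benzyloxy)-2-[3,4-bis(benzyloxy)phenyl]-8-{(2R,3R,4R)-5,7-bis(benzyloxy)-2-[3,4-bis(benzyloxy)phenyl]-3-hydroxychroman-4-yl}-3-hydroxychroman-4-yl]acetate
Conditions: Yb(OTf)3 (0.5 equiv), 6 (3 equiv), CH2Cl2, 4 Å MS, 0 °C → rt, slow addition of 15
Reagents that add atoms: none
Why: Lewis-acid-mediated flavan-3,4-diol/flavan-3-ol condensation (Friedel–Crafts alkylation), in which the C4 hydroxyl of 15 is ionised and C8 of 6 adds to the cation from the β face, trans to the 3-OH and anti to the 2-aryl group, which sets the 4β→8 (4R) bond; excess 6 suppresses self-condensation.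

Step 10
Reactants: 16 nona-benzyl-protected dimer
Product: 17 epicatechin-(4β→8)-4β-carboxymethylepicatechin (CNP0190976.1)
Conditions: H2 (1 atm), Pd(OH)2/C, THF/MeOH/H2O, rt
Reagents that add atoms: none
Why: Catalytic hydrogenolysis cleaves the eight benzyl ethers and the benzyl ester without touching the stereocentres or the interflavan bond.

Compound list
1 | (−)-epicatechin, (2R,3R)-2-(3,4-dihydroxyphenyl)chromane-3,5,7-triol | C1c2c(O)cc(O)cc2O[C@H](c2ccc(O)c(O)c2)[C@@H]1O | starting material
2 | 5,7,3′,4′-tetra-O-benzyl-(−)-epicatechin | C1c2c(OCc3ccccc3)cc(OCc3ccccc3)cc2O[C@H](c2ccc(OCc3ccccc3)c(OCc3ccccc3)c2)[C@@H]1O | intermediate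
3 | (2R,3R,4S)-5,7-bis(benzyloxy)-2-[3,4-bis(benzyloxy)phenyl]-4-(2-ethoxyethoxy)chroman-3-ol | CCOCCO[C@H]1c2c(OCc3ccccc3)cc(OCc3ccccc3)cc2O[C@H](c2ccc(OCc3ccccc3)c(OCc3ccccc3)c2)[C@@H]1O | intermediate
4 | benzyl acetate | CC(=O)OCc1ccccc1 | starting material
5 | 1-(benzyloxy)-1-(tert-butyldimethylsilyloxy)ethene | C=C(OCc1ccccc1)O[Si](C)(C)C(C)(C)C | intermediate
6 | benzyl 2-[(2R,3R,4S)-5,7-bis(benzyloxy)-2-[3,4-bis(benzyloxy)phenyl]-3-hydroxychroman-4-yl]acetate (2,3-cis-3,4-trans) | O=C(OCc1ccccc1)C[C@H]1c2c(OCc3ccccc3)cc(OCc3ccccc3)cc2O[C@H](c2ccc(OCc3ccccc3)c(OCc3ccccc3)c2)[C@@H]1O | intermediate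
7 | 3,4-bis(benzyloxy)benzaldehyde | O=Cc1ccc(OCc2ccccc2)c(OCc2ccccc2)c1 | starting material
8 | 1,2-bis(benzyloxy)-4-(dimethoxymethyl)benzene | COC(OC)c1ccc(OCc2ccccc2)c(OCc2ccccc2)c1 | intermediate
9 | 3,5-bis(benzyloxy)phenol | Oc1cc(OCc2ccccc2)cc(OCc2ccccc2)c1 | starting material
10 | 1,2-bis(benzyloxy)-4-[chloro(methoxy)methyl]benzene (racemic, not isolated) | COC(Cl)c1ccc(OCc2ccccc2)c(OCc2ccccc2)c1 | intermediate
11 | 1,3-bis(benzyloxy)-5-{[3,4-bis(benzyloxy)phenyl](methoxy)methoxy}benzene (racemic mixed acetal) | COC(Oc1cc(OCc2ccccc2)cc(OCc2ccccc2)c1)c1ccc(OCc2ccccc2)c(OCc2ccccc2)c1 | intermediate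
12 | glycolaldehyde dimer (1,4-dioxane-2,5-diol) | OC1COC(O)CO1 | starting material
13 | (Z)-1,2-bis(trimethylsilyloxy)ethene | C[Si](C)(C)O/C=C\O[Si](C)(C)C | intermediate
14 | all-cis 5,7-bis(benzyloxy)-2-[3,4-bis(benzyloxy)phenyl]-3,4-bis(trimethylsilyloxy)chroman (2α-aryl, 3α-O, 4α-O; not isolated) | C[Si](C)(C)O[C@@H]1c2c(OCc3ccccc3)cc(OCc3ccccc3)cc2O[C@H](c2ccc(OCc3ccccc3)c(OCc3ccccc3)c2)[C@@H]1O[Si](C)(C)C | intermediate
15 | (2R,3R,4R)-5,7-bis(benzyloxy)-2-[3,4-bis(benzyloxy)phenyl]chromane-3,4-diol (all-cis) | O[C@@H]1c2c(OCc3ccccc3)cc(OCc3ccccc3)cc2O[C@H](c2ccc(OCc3ccccc3)c(OCc3ccccc3)c2)[C@@H]1O | intermediate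
16 | nona-benzyl-protected dimer, upper unit (2R,3R,4R) joined 4β→8 to lower unit (2R,3R,4S) | O=C(OCc1ccccc1)C[C@H]1c2c(OCc3ccccc3)cc(OCc3ccccc3)c([C@H]3c4c(OCc5ccccc5)cc(OCc5ccccc5)cc4O[C@H](c4ccc(OCc5ccccc5)c(OCc5ccccc5)c4)[C@@H]3O)c2O[C@H](c2ccc(OCc3ccccc3)c(OCc3ccccc3)c2)[C@@H]1O | intermediate
17 | epicatechin-(4β→8)-4β-carboxymethylepicatechin (CNP0190976.1) | O=C(O)C[C@H]1c2c(O)cc(O)c([C@H]3c4c(O)cc(O)cc4O[C@H](c4ccc(O)c(O)c4)[C@@H]3O)c2O[C@H](c2ccc(O)c(O)c2)[C@@H]1O | target

Total step count: 10
Longest linear sequence: 5 steps (steps 1, 2, 4, 9, 10 or steps 5, 6, 8, 9, 10)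

Steps most likely to fail

Step 8 (proposed new method). The ion pair may discriminate the two faces of C2 poorly, the open-chain adduct may form with the wrong 2,3-relationship, or the silylium catalyst may ionise the C4 silyl ether of 14 and cause over-reaction. The fallback uses known chemistry and sets out from 11 and 13. The racemic oxa-Povarov annulation is run with SnCl4 (CH2Cl2, −78 °C; then K2CO3, MeOH) and should give 15 together with its enantiomer, the (2S,3S,4S)-diol F1. This racemate is coupled with enantiopure 6 under the conditions of step 9, which should give 16 and its diastereomer, the ent-epicatechin-(4α→8)-linked protected dimer F2. The two are diastereomers and are separated by chromatography; the route is rejoined at 16.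

Step 9. The C4 cation from 15 may be captured by ring A of a second molecule of 15 or of 16 (oligomerisation), or by C6 instead of C8 of 6. The fallback sets out from 15 and changes the electrophile to a ring-A-deactivated one. Bromination with NBS (CH2Cl2, −20 °C) at C8 should give the 8-bromo diol F3. Its condensation with 6 (Yb(OTf)3, CH2Cl2) should give the 8-bromo protected dimer F4. Hydrogenolysis (H2, Pd(OH)2/C, Et3N, THF/MeOH) then removes bromine together with all benzyl groups and rejoins the route at 17.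

Step 6. The phenoxide may be alkylated on a ring carbon instead of oxygen, and the acid-labile acetal may ionise during isolation. The fallback sets out from 9. Williamson etherification with 3,4-bis(benzyloxy)benzyl chloride (ClCc1ccc(OCc2ccccc2)c(OCc2ccccc2)c1; K2CO3, DMF) gives the aryl benzyl ether F5. DDQ oxidation of its electron-rich benzylic C–H in the presence of MeOH (CH2Cl2, 4 Å MS, 0 °C) should give the mixed acetal and rejoins the route at 11.

Further compounds
F1 | step 8 | (2S,3S,4S)-5,7-bis(benzyloxy)-2-[3,4-bis(benzyloxy)phenyl]chromane-3,4-diol (enantiomer of 15) | O[C@H]1c2c(OCc3ccccc3)cc(OCc3ccccc3)cc2O[C@@H](c2ccc(OCc3ccccc3)c(OCc3ccccc3)c2)[C@H]1O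
F2 | step 8 | diastereomer of 16 with the enantiomeric upper unit joined 4α→8 to the same lower unit | O=C(OCc1ccccc1)C[C@H]1c2c(OCc3ccccc3)cc(OCc3ccccc3)c([C@@H]3c4c(OCc5ccccc5)cc(OCc5ccccc5)cc4O[C@@H](c4ccc(OCc5ccccc5)c(OCc5ccccc5)c4)[C@H]3O)c2O[C@H](c2ccc(OCc3ccccc3)c(OCc3ccccc3)c2)[C@@H]1O
F3 | step 9 | 8-bromo derivative of 15 (2α-aryl, 3α-OH, 4α-OH) | O[C@@H]1c2c(OCc3ccccc3)cc(OCc3ccccc3)c(Br)c2O[C@H](c2ccc(OCc3ccccc3)c(OCc3ccccc3)c2)[C@@H]1O
F4 | step 9 | 16 bearing bromine at C8 of the upper unit | O=C(OCc1ccccc1)C[C@H]1c2c(OCc3ccccc3)cc(OCc3ccccc3)c([C@H]3c4c(OCc5ccccc5)cc(OCc5ccccc5)c(Br)c4O[C@H](c4ccc(OCc5ccccc5)c(OCc5ccccc5)c4)[C@@H]3O)c2O[C@H](c2ccc(OCc3ccccc3)c(OCc3ccccc3)c2)[C@@H]1O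
F5 | step 6 | 1,3-bis(benzyloxy)-5-{[3,4-bis(benzyloxy)phenyl]methoxy}benzene | O(Cc1ccc(OCc2ccccc2)c(OCc2ccccc2)c1)c1cc(OCc2ccccc2)cc(OCc2ccccc2)c1
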